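**Retrosynthetic overview**
1. Target 31 ← one acid step removing the benzylidene acetal and tert-butyl ester of 30 ← Stille coupling of α-iodoenone 24 with (E)-heptenylstannane 29.
2. The cyclohexenone (the only carbocycle) ← intramolecular aldol condensation of epoxy 1,5-diketone 20: the methyl-ketone enolate closes onto the dioxanone carbonyl, with the epoxide and carbinol stereocentres already in place.
3. Diketone 20 ← MeLi opening and oxidation of epoxy δ-lactone 18 ← nucleophilic epoxidation of the cis-fused unsaturated lactone 17, anti to its axial acetal oxygen.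
4. Lactone 17 ← Z-selective Horner–Wadsworth–Emmons union and lactonisation of aldehyde 5 (from diethyl L-tartrate, sets the carbinol centre) with phosphonate 15 (carries the tiglate side chain).
5. Ring order: dioxane acetal → unsaturated lactone → oxirane → lactone opened → carbocycle by aldol.

Assumption: the SMILES is taken literally, that is the (1S,5R,6S) isomer with the secondary hydroxyl trans to the epoxide oxygen and both side-chain alkenes E.

**Route**

Step 1
Reactants: 1 diethyl L-tartrate
Product: 2 diethyl 2,3-O-benzylidene-L-tartrate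
Conditions: PhCH(OMe)2, TsOH (cat.), toluene, reflux (MeOH distilled off)
Reagents that add atoms: benzaldehyde dimethyl acetal, COC(OC)c1ccccc1
Why: Acid-catalysed transacetalisation ties the 1,2-diol up as a dioxolane without touching the two tartrate stereocentres, which are the only source of chirality in the route.

Step 2
Reactants: 2 diethyl 2,3-O-benzylidene-L-tartrate
Product: 3 2,3-O-benzylidene-L-threitol
Conditions: LiAlH4, THF, 0 °C → rt
Reagents that add atoms: none
Why: Hydride reduction of both esters to primary alcohols leaves the acetal and the stereocentres untouched.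

Step 3
Reactants: 3 2,3-O-benzylidene-L-threitol
Product: 4 1,3-O-benzylidene-L-threitol
Conditions: TsOH (cat.), CH2Cl2, rt, then crystallisation
Reagents that add atoms: none
Why: Acid-catalysed acetal migration under thermodynamic control gives the six-membered benzylidene acetal with phenyl and CH2OH equatorial and the 5-OH axial, which fixes the acetal centre and frees one primary and one secondary hydroxyl.

Step 4
Reactants: 4 1,3-O-benzylidene-L-threitol
Product: 5 2,4-O-benzylidene-L-threose
Conditions: TEMPO (cat.), PhI(OAc)2, CH2Cl2, rt (used crude)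
Reagents that add atoms: none
Why: The oxoammonium (TEMPO) oxidation is selective for the primary alcohol and stops at the aldehyde, so the axial secondary hydroxyl needed for lactonisation stays free.

Step 5
Reactants: 6 tert-butyl 2-bromopropanoate
Product: 8 tert-butyl 2-(triphenylphosphoranylidene)propanoate, via phosphonium bromide 7 (not isolated)
Conditions: PPh3, toluene, 90 °C; then NaOH (aq), CH2Cl2, rt
Reagents that add atoms: triphenylphosphine, c1ccc(cc1)P(c1ccccc1)c1ccccc1
Why: SN2 quaternisation of the phosphine followed by deprotonation gives the ester-stabilised Wittig ylide.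

Step 6
Reactants: 8 tert-butyl 2-(triphenylphosphoranylidene)propanoate and 9 glycolaldehyde dimer
Product: 10 tert-butyl (E)-4-hydroxy-2-methylbut-2-enoate
Conditions: CH2Cl2, reflux
Reagents that add atoms: none
Why: Wittig olefination of the monomeric hydroxy aldehyde with a stabilised α-methyl ylide is reversible at the betaine stage and gives the E (tiglate) alkene.

Step 7
Reactants: 10 tert-butyl (E)-4-hydroxy-2-methylbut-2-enoate
Product: 11 tert-butyl (E)-4-bromo-2-methylbut-2-enoate
Conditions: CBr4, PPh3, CH2Cl2, 0 °C
Reagents that add atoms: carbon tetrabromide, BrC(Br)(Br)Br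
Why: The Appel reaction replaces the primary allylic hydroxyl by bromide in an SN2 step that leaves the alkene geometry and the tert-butyl ester intact.

Step 8
Reactants: 12 diphenyl phosphite and 13 methyl bromoacetate
Product: 14 methyl 2-(diphenoxyphosphoryl)acetate
Conditions: Et3N, CH2Cl2, 0 °C → rt
Reagents that add atoms: none
Why: Michaelis–Becker-type P-alkylation of the phosphite anion gives the diaryl phosphonoacetate needed for a Z-selective olefination.

Step 9
Reactants: 14 methyl 2-(diphenoxyphosphoryl)acetate and 11 tert-butyl (E)-4-bromo-2-methylbut-2-enoate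
Product: 15 1-tert-butyl 6-methyl (E)-5-(diphenoxyphosphoryl)-2-methylhex-2-enedioate
Conditions: NaH, THF, 0 °C; then 11, 0 °C → rt (14 in slight excess)
Reagents that add atoms: none
Why: SN2 C-alkylation of the sodium phosphonoacetate at the primary allylic bromide attaches the whole tiglate side chain, the α-methyl group disfavouring conjugate addition.

Step 10
Reactants: 5 2,4-O-benzylidene-L-threose and 15 1-tert-butyl 6-methyl (E)-5-(diphenoxyphosphoryl)-2-methylhex-2-enedioate
Product: 17 cis-fused unsaturated benzylidene lactone, via hydroxy enoate 16 (not isolated)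
Conditions: NaH, THF, −78 → 0 °C; then PPTS (cat.), toluene, 60 °C
Reagents that add atoms: none
Why: Horner–Wadsworth–Emmons olefination with a diaryl phosphonate (Ando variant) gives the kinetic Z-enoate, and only this isomer can lactonise onto the free axial hydroxyl, so the six-membered lactone locks the alkene geometry.

Step 11
Reactants: 17 cis-fused unsaturated benzylidene lactone
Product: 18 epoxy lactone
Conditions: t-BuOOH, n-BuLi, THF, −78 → 0 °C
Reagents that add atoms: tert-butyl hydroperoxide, CC(C)(C)OO
Why: Weitz–Scheffer nucleophilic epoxidation puts the peroxide on the β-carbon axially and anti to the adjacent pseudoaxial acetal oxygen, which sets both oxirane centres trans to the carbinol oxygen, while the less electrophilic acyclic tert-butyl tiglate is left alone.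

Step 12
Reactants: 18 epoxy lactone
Product: 19 methyl hemiketal
Conditions: MeLi (1.05 equiv), THF, −78 °C
Reagents that add atoms: methyllithium, [Li]C
Why: 1,2-addition of MeLi to the lactone carbonyl stops at the tetrahedral lithium hemiketalate at low temperature and supplies the methyl-ketone carbon that becomes the enone α-carbon.

Step 13
Reactants: 19 methyl hemiketal
Product: 20 epoxy 1,5-diketone
Conditions: Dess–Martin periodinane, NaHCO3, CH2Cl2, rt (used at once, no chromatography)
Reagents that add atoms: none
Why: Dess–Martin oxidation acts on the secondary hydroxyl of the open-chain hydroxy ketone tautomer under buffered, non-enolising conditions that spare the base-labile β,γ-epoxy ketone.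

Step 14
Reactants: 20 epoxy 1,5-diketone
Product: 23 tricyclic enone, via lithium aldolate 21 (not isolated), via tertiary mesylate 22 (not isolated)
Conditions: LiN(SiMe3)2, THF, −78 °C; then MsCl, Et3N, −78 → 0 °C
Reagents that add atoms: none
Why: Intramolecular aldol condensation in which kinetic deprotonation takes the methyl ketone (its other α-carbon is quaternary and the dioxanone α-hydrogens are slowed by their oxygen substituents), the enolate closes 6-(enolendo)-exo-trig onto the activated dioxanone carbonyl, and in-flask mesylation with E1cB loss removes the transient carbinol centre.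

Step 15
Reactants: 23 tricyclic enone
Product: 24 α-iodoenone
Conditions: I2, pyridine, DMAP (cat.), CH2Cl2, 0 °C → rt
Reagents that add atoms: iodine, [I][I]
Why: Johnson α-iodination of an enone (amine conjugate addition, iodination of the enolate, elimination) is mild enough for epoxy enones of this class.

Step 16
Reactants: 25 hept-1-yne
Product: 27 (E)-1-iodohept-1-ene, via alkenylzirconocene 26 (not isolated)
Conditions: Cp2Zr(H)Cl, CH2Cl2, rt; then I2, 0 °C
Reagents that add atoms: iodine, [I][I]
Why: syn-Hydrozirconation places zirconium on the terminal carbon and iodinolysis proceeds with retention, giving the geometrically pure E-iodide.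

Step 17
Reactants: 27 (E)-1-iodohept-1-ene
Product: 29 (E)-tributyl(hept-1-enyl)stannane, via alkenyllithium 28 (not isolated)
Conditions: n-BuLi, Et2O, −78 °C; then Bu3SnCl, −78 °C → rt
Reagents that add atoms: tributyltin chloride, CCCC[Sn](Cl)(CCCC)CCCC
Why: Iodine–lithium exchange and stannylation both go with retention at the sp2 carbon, which avoids the E/Z mixtures of radical hydrostannation.

Step 18
Reactants: 24 α-iodoenone and 29 (E)-tributyl(hept-1-enyl)stannane
Product: 30 benzylidene acetal tert-butyl ester of the target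
Conditions: Pd2(dba)3 (cat.), AsPh3, CuI, NMP, rt
Reagents that add atoms: none
Why: Stille coupling under neutral, ligand-accelerated conditions transfers the alkenyl group with retention of E geometry and tolerates the base-sensitive epoxy enone.

Step 19
Reactants: 30 benzylidene acetal tert-butyl ester of the target
Product: 31 CNP0332048.4
Conditions: TFA, CH2Cl2, H2O, 0 °C → rt
Reagents that add atoms: none
Why: Acidolysis cleaves the tert-butyl ester (loss of isobutene) and hydrolyses the benzylidene acetal in one operation, the electron-poor α,β-epoxy ketone being resistant to acid-induced opening.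

**Compound list**
1 | diethyl L-tartrate, (2R,3R) | CCOC(=O)[C@H](O)[C@@H](O)C(=O)OCC | starting material
2 | diethyl (4R,5R)-2-phenyl-1,3-dioxolane-4,5-dicarboxylate | CCOC(=O)[C@@H]1OC(c2ccccc2)O[C@H]1C(=O)OCC | intermediate
3 | [(4S,5S)-2-phenyl-1,3-dioxolane-4,5-diyl]dimethanol | OC[C@@H]1OC(c2ccccc2)O[C@H]1CO | intermediate
4 | (2R,4S,5S)-4-(hydroxymethyl)-2-phenyl-1,3-dioxan-5-ol (phenyl and CH2OH equatorial, OH axial) | OC[C@@H]1O[C@H](c2ccccc2)OC[C@@H]1O | intermediate
5 | (2R,4R,5S)-5-hydroxy-2-phenyl-1,3-dioxane-4-carbaldehyde | O=C[C@@H]1O[C@H](c2ccccc2)OC[C@@H]1O | intermediate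
6 | tert-butyl 2-bromopropanoate (racemic) | CC(Br)C(=O)OC(C)(C)C | starting material
7 | [1-(tert-butoxycarbonyl)ethyl]triphenylphosphonium bromide | CC(C(=O)OC(C)(C)C)[P+](c1ccccc1)(c1ccccc1)c1ccccc1.[Br-] | intermediate
8 | tert-butyl 2-(triphenylphosphoranylidene)propanoate | CC(C(=O)OC(C)(C)C)=P(c1ccccc1)(c1ccccc1)c1ccccc1 | intermediate
9 | glycolaldehyde dimer (1,4-dioxane-2,5-diol) | OC1COC(O)CO1 | starting material
10 | tert-butyl (E)-4-hydroxy-2-methylbut-2-enoate | OC/C=C(\C)C(=O)OC(C)(C)C | intermediate
11 | tert-butyl (E)-4-bromo-2-methylbut-2-enoate | BrC/C=C(\C)C(=O)OC(C)(C)C | intermediate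
12 | diphenyl phosphite | O=[PH](Oc1ccccc1)Oc1ccccc1 | starting material
13 | methyl bromoacetate | COC(=O)CBr | starting material
14 | methyl 2-(diphenoxyphosphoryl)acetate | COC(=O)CP(=O)(Oc1ccccc1)Oc1ccccc1 | intermediate
15 | 1-tert-butyl 6-methyl (E)-5-(diphenoxyphosphoryl)-2-methylhex-2-enedioate (racemic at C-5) | COC(=O)C(C/C=C(\C)C(=O)OC(C)(C)C)P(=O)(Oc1ccccc1)Oc1ccccc1 | intermediate
16 | (Z)-enoate from 5 and 15: methyl ester cis to the dioxanyl group, free axial 5-OH | COC(=O)/C(C/C=C(\C)C(=O)OC(C)(C)C)=C\[C@@H]1O[C@H](c2ccccc2)OC[C@@H]1O | intermediate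
17 | tert-butyl (2E)-2-methyl-4-[(2R,4aS,8aS)-6-oxo-2-phenyl-4,4a,6,8a-tetrahydropyrano[3,2-d][1,3]dioxin-7-yl]but-2-enoate (cis-fused) | O=C1O[C@H]2CO[C@@H](c3ccccc3)O[C@H]2C=C1C/C=C(\C)C(=O)OC(C)(C)C | intermediate
18 | 7,8-epoxide of 17, oxirane oxygen trans to the acetal oxygen on C-8a | O=C1O[C@H]2CO[C@@H](c3ccccc3)O[C@H]2[C@@H]3O[C@]13C/C=C(\C)C(=O)OC(C)(C)C | intermediate
19 | methyl hemiketal of 18 (lactone C=O replaced by C(OH)CH3, anomer mixture) | CC1(O)O[C@H]2CO[C@@H](c3ccccc3)O[C@H]2[C@@H]3O[C@]13C/C=C(\C)C(=O)OC(C)(C)C | intermediate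
20 | tert-butyl (2E)-4-[(2S,3S)-2-acetyl-3-[(2R,4S)-5-oxo-2-phenyl-1,3-dioxan-4-yl]oxiran-2-yl]-2-methylbut-2-enoate | CC(=O)[C@@]1(C/C=C(\C)C(=O)OC(C)(C)C)O[C@H]1[C@@H]2O[C@H](c3ccccc3)OCC2=O | intermediate
21 | lithium alkoxide of the cyclised aldol (acetyl CH3 carbon bonded to the former dioxanone carbonyl carbon; carbinol configuration not defined) | [Li+].[O-]C12CO[C@@H](c3ccccc3)O[C@H]1[C@@H]1O[C@]1(C/C=C(\C)C(=O)OC(C)(C)C)C(=O)C2 | intermediate
22 | methanesulfonate of the aldol 21 | CS(=O)(=O)OC12CO[C@@H](c3ccccc3)O[C@H]1[C@@H]1O[C@]1(C/C=C(\C)C(=O)OC(C)(C)C)C(=O)C2 | intermediate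
23 | tricyclic enone: target skeleton with H in place of heptenyl, the secondary O and the CH2O bridged as benzylidene acetal, tert-butyl ester | O=C1C=C2CO[C@@H](c3ccccc3)O[C@H]2[C@@H]2O[C@]12C/C=C(\C)C(=O)OC(C)(C)C | intermediate
24 | α-iodo derivative of 23 (iodine on the enone α-carbon) | O=C1C(I)=C2CO[C@@H](c3ccccc3)O[C@H]2[C@@H]2O[C@]12C/C=C(\C)C(=O)OC(C)(C)C | intermediate
25 | hept-1-yne | CCCCCC#C | starting material
26 | (E)-hept-1-enylzirconocene chloride | CCCCC/C=C/[Zr](Cl)(C1C=CC=C1)C1C=CC=C1 | intermediate
27 | (E)-1-iodohept-1-ene | CCCCC/C=C/I | intermediate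
28 | (E)-hept-1-enyllithium | CCCCC/C=C/[Li] | intermediate
29 | (E)-tributyl(hept-1-enyl)stannane | CCCCC/C=C/[Sn](CCCC)(CCCC)CCCC | intermediate
30 | benzylidene acetal (phenyl equatorial) and tert-butyl ester of the target | CCCCC/C=C/C1=C2CO[C@@H](c3ccccc3)O[C@H]2[C@@H]3O[C@]3(C/C=C(\C)C(=O)OC(C)(C)C)C1=O | intermediate
31 | (2E)-4-[(1S,5R,6S)-3-[(1E)-hept-1-en-1-yl]-5-hydroxy-4-(hydroxymethyl)-2-oxo-7-oxabicyclo[4.1.0]hept-3-en-1-yl]-2-methylbut-2-enoic acid | CCCCC/C=C/C1=C(CO)[C@@H](O)[C@@H]2O[C@]2(C/C=C(\C)C(=O)O)C1=O | target

**Step count**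
Total: 19 steps. Longest linear sequence: 12 steps (1–4, 10–15, 18, 19; the side-chain arm 5, 6, 7, 9, 10–15, 18, 19 is equally long), that is 12/19 = 0.63.

**Steps most likely to fail, with fallbacks**

Step 11 (epoxidation of the α-substituted unsaturated lactone). The lactone may be too unreactive toward t-BuOOLi, or the tiglate may compete. The fallback changes the order so that the alkene is epoxidised as an electron-rich olefin. It sets out from 17: MeLi in THF at −78 °C gives the unsaturated methyl hemiketal F1. mCPBA with NaHCO3 in CH2Cl2 at 0 °C then epoxidises the ring alkene from the face opposite the axial acetal oxygen and leaves the electron-poor tiglate alone. This gives 19, where it comes back to the route before step 13.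

Step 14 (aldol ring closure). LiN(SiMe3)2 may deprotonate the dioxanone side, which would open the epoxide by E1cB or give the wrong aldol. The fallback makes the enolate regiospecifically without an amide base. It sets out from 18: Me3SiCH2Li in THF at −78 °C gives the silylmethyl hemiketal F2, and Dess–Martin oxidation gives the α-silyl diketone F3. CsF in THF at −40 °C cleaves the C–Si bond, so only the wanted enolate forms, and it closes to the β-hydroxy ketone F4, which is isolated. MsCl and Et3N then take F4 through the mesylate 22 to 23, where it comes back to the route.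

Step 15 (iodination of the hindered, fully β-substituted enone). If 23 does not iodinate cleanly, the heptenyl group is brought in before ring closure and the iodide and Stille steps are dropped. The fallback sets out from 18. Heptanal with CHI3 and CrCl2 in THF gives (E)-1-iodooct-1-ene F5, and n-BuLi at −78 °C converts it into (E)-oct-1-enyllithium F6. F6 adds to lactone 18 to give the enone hemiketal F7, and Dess–Martin oxidation gives the enone diketone F8. Catalytic DBU in CH2Cl2 removes the γ-proton of the enone, its only enolisable position. The dienolate closes through its α-carbon onto the dioxanone carbonyl to give the aldol F9, which loses water in the same flask. This gives 30, where it comes back to the route before step 19. If some Z side-chain isomer forms, it is equilibrated to E with a trace of I2.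

**Further compounds**
F1 | step 11 | unsaturated methyl hemiketal (17 with the lactone C=O replaced by C(OH)CH3) | CC1(O)O[C@H]2CO[C@@H](c3ccccc3)O[C@H]2C=C1C/C=C(\C)C(=O)OC(C)(C)C
F2 | step 14 | (trimethylsilyl)methyl hemiketal of 18 | C[Si](C)(C)CC1(O)O[C@H]2CO[C@@H](c3ccccc3)O[C@H]2[C@@H]3O[C@]13C/C=C(\C)C(=O)OC(C)(C)C
F3 | step 14 | α-trimethylsilyl analogue of diketone 20 | C[Si](C)(C)CC(=O)[C@@]1(C/C=C(\C)C(=O)OC(C)(C)C)O[C@H]1[C@@H]2O[C@H](c3ccccc3)OCC2=O
F4 | step 14 | tricyclic β-hydroxy ketone (free alcohol of 21) | OC12CO[C@@H](c3ccccc3)O[C@H]1[C@@H]1O[C@]1(C/C=C(\C)C(=O)OC(C)(C)C)C(=O)C2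
F5 | step 15 | (E)-1-iodooct-1-ene | CCCCCC/C=C/I
F6 | step 15 | (E)-oct-1-enyllithium | CCCCCC/C=C/[Li]
F7 | step 15 | (E)-oct-1-enyl hemiketal of 18 | CCCCCC/C=C/C1(O)O[C@H]2CO[C@@H](c3ccccc3)O[C@H]2[C@@H]3O[C@]13C/C=C(\C)C(=O)OC(C)(C)C
F8 | step 15 | (E)-non-2-enoyl analogue of diketone 20 | CCCCCC/C=C/C(=O)[C@@]1(C/C=C(\C)C(=O)OC(C)(C)C)O[C@H]1[C@@H]2O[C@H](c3ccccc3)OCC2=O
F9 | step 15 | tricyclic β-hydroxy ketone bearing the (E)-hept-1-enyl group on the ketone α-carbon | CCCCC/C=C/C1C(=O)[C@@]2(C/C=C(\C)C(=O)OC(C)(C)C)O[C@H]2[C@@H]2O[C@H](c3ccccc3)OCC12O
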